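(The numbers in the tables were computed with constants of no real substance.)

Free monomer and monomer in chains together stayed close to the whole charge in the earlier runs, 33% and 67% at the last north reading, so I counted every monomer lost as a unit in a chain.

| setting | north | south-west | ash | elm |
|---|---|---|---|---|
| free monomer | 0.66 M | 0.66 M | 0.66 M | 1.2 M |
| initiator | 1.5 mol% | 2 mol% | 1 mol% | 1 mol% |
| remark | run made earlier | run made earlier |  |  |
| time |  |  | 25 min | 25 min |

- north (time / min: monomer in chains / %, free monomer / %): 1.00: 24, 80; 2.00: 35, 65; 3.00: 53, 45; 4.00: 61, 36; 5.00: 67, 33
- south-west (time / min: monomer in chains / %, free monomer / %): 1.00: 27, 73; 2.00: 40, 60; 3.00: 54, 44; 4.00: 65, 33; 5.00: 73, 26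

(readings scatter by 1.5 percentage points)

- percentages count the free monomer that a species holds: one self-condensation product counts as two
- the average divides the monomer in chains by the number of chains, living and dead together; two radicals that join make one chain
- steps thought possible: 2 growing radical -> dead chain; free monomer + initiating radical -> growing radical + monomer in chains; 2 free monomer -> self-condensation product; initiator -> 2 initiating radical; free monomer + growing radical -> monomer in chains + growing radical
- the earlier runs do not show the number of chains; that part of a forecast is a guess

* which of the two ends with the longer chains by the average number of monomer units in a chain (living and dead chains, two that joined counted as one) ("neither" if they lie within 10%) (ash / elm / neither)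
* average number of monomer units in a chain (living and dead chains, two that joined counted as one) at the end, ash
* average number of monomer units in a chain (living and dead chains, two that joined counted as one) at the end, elm

I read the south-west decay as 0.269 /min. Taking the rate to follow the root of the initiator concentration, as radicals ending in pairs require, gave ash 0.191 /min and elm a faster 0.257 /min, so I expected nearly all the monomer in ash to be in chains by 25 min, and sooner in elm.

Then I followed one initiator molecule. It splits into two initiating radicals, each starts a growing radical, and two of those join (termination by combination), which makes one chain per initiator split. The two amounts I set against each other were monomer charged and initiator charged, and their ratio was 100 in both flasks: the units per initiator. As long as every initiating radical goes on to a chain, the average length is this ratio times the share of monomer reacted, divided by the share of initiator split. Splitting is first order, so at one temperature equal times split equal shares. I said neither, but the earlier runs gave me no number of chains.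

The forecast said neither, with 170 for ash and 170 for elm: “Both charges have the same initiator-to-monomer ratio, so both averages match”, with a guessed 60% split.

The simulation gave neither, with 232 for ash and 234 for elm.

    2 growing radical → dead chain (k = 6.00 × 10⁷ /M/s)
    free monomer + initiating radical → growing radical + monomer in chains (k = 1.00 × 10⁶ /M/s)
    2 free monomer → self-condensation product (k = 1.20 × 10⁻⁶ /M/s)
    initiator → 2 initiating radical (k = 3.70 × 10⁻⁴ /s)
    free monomer + growing radical → monomer in chains + growing radical, rate k5*[growing radical]*[free monomer] (k = 16000 /M/s)

Ash had 57% of its initiator left, and the units per initiator then gave 232. Neither flask was at rest at 25 min, with initiator still at 57% in ash and 57% in elm. At ten times the time, 250 min, initiator stood at 0.389% in ash, and the lengths had fallen to 166 for ash and 206 for elm, more than 10% apart. Ash then held 0.00398 M of dead chain and 0.00519 M of initiating radical.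

With 4 mol% of initiator in the ash recipe, the units per initiator are 25.0, and the same split share gives 58.7. The computed flask gave 85.7, with free monomer at 0% and 0.00708 M of initiating radical standing.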